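**Plan**
- Cuts, in retrosynthetic order: C11–C12 of the spirolactone (homoenolate addition to a C11 lactone); C8–C9 and C10–C11 of rings B and C (intramolecular oxazole–alkyne cycloaddition); C9a–C9 (alkynylation of the lactam carbon) and N4–C5 (N-alkylation); C18–C19 and C21–C20 of the appended lactone.
- Enabling feature: in the appended lactone (O, C18, C19, C20, C21) the ring oxygen is flanked by C18 and C21, so the ring is a reduced 2-methoxy-3-methylfuran, which is what a 5-methoxyoxazole and a propyne unit give. N4 sits on C3 next to C18 and can hold the propyne through a temporary N–Si tether.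
- Forward order: L-pyroglutamic acid → C3 oxazole → key step → γ-keto ester → appended lactone → lactone masked as methyl acetal → N-alkylation and alkynylation → rings B and C by a second oxazole–alkyne cycloaddition → conjugate reduction → spirolactone → unmasking.
- Stereochemistry: C3 is bought (L-pyroglutamic acid) and C13 is bought (the (2R)-bromo ester). C18 (Felkin–Anh reduction), C20 (kinetic protonation), C9a (anti addition to the iminium ion), C8/C9/C10 (ring-controlled protonation and hydride delivery) and C11 (thermodynamic spiroketal) are relayed.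

Key step: step 4

Remark: atom numbers follow Stemona numbering (N4; C1–C3 and C9a in the pyrrolidine; C5–C9 in the azepane; O, C8–C11 in the tetrahydrofuran; C12–C14 in the spirolactone; C18–C21 in the appended lactone). The target is read from the SMILES as 3S,8R,9R,9aS,10S,11S,13S,18S,20S.
Remark: C20 in 11–13 and the mask carbon C21 in 16, 17, 21–27, 31 and 32 are carried as epimer or anomer mixtures; they converge in steps 6 and 16.

**Step 1**
Reactants: 1 prop-1-yn-1-ylmagnesium bromide; 2 dichlorodimethylsilane
Product: 3 chloro(dimethyl)(prop-1-yn-1-yl)silane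
Conditions: 2 (3 equiv), THF, −78 to 23 °C; distillation
Reagents that add atoms: none
Why: Salt metathesis of the alkynyl Grignard reagent at silicon, with excess dichlorosilane to stop at monosubstitution, should give the alkynylchlorosilane.

**Step 2**
Reactants: 4 L-pyroglutamic acid; 5 L-alanine methyl ester hydrochloride
Product: 6 methyl N-[(2S)-5-oxopyrrolidine-2-carbonyl]-L-alaninate
Conditions: dicyclohexylcarbodiimide, 1-hydroxybenzotriazole (cat.), Et3N, DMF, 0 to 23 °C
Reagents that add atoms: none
Why: Carbodiimide amide coupling through the benzotriazolyl active ester should join the two amino acid units without epimerisation at C3.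

**Step 3**
Reactants: 6 methyl N-[(2S)-5-oxopyrrolidine-2-carbonyl]-L-alaninate
Product: 7 (5S)-5-(5-methoxy-4-methyl-1,3-oxazol-2-yl)pyrrolidin-2-one
Conditions: P2O5, CHCl3, 61 °C
Reagents that add atoms: none
Why: Cyclodehydration of the N-acyl α-amino ester (Robinson–Gabriel type) closes the 5-methoxyoxazole, the alanine stereocentre becoming the sp2 carbon C4 of the oxazole.

**Step 4**
Reactants: 7 (5S)-5-(5-methoxy-4-methyl-1,3-oxazol-2-yl)pyrrolidin-2-one; 3 chloro(dimethyl)(prop-1-yn-1-yl)silane
Product: 11 methyl 2-methyl-4-oxo-4-[(2S)-5-oxopyrrolidin-2-yl]butanoate (both C2 epimers), via N-silyl lactam 8 (not isolated), via bridged cycloadduct 9 (not isolated), via silylated methoxyfuran 10 (not isolated)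
Conditions: 3 (1.2 equiv), Et3N, PhMe, 0 to 23 °C; filter; 1,2-Cl2C6H4, 180 °C; then MeOH, 1 M aq HCl, 23 °C
Reagents that add atoms: water, O
Why: Proposed new method: N-silylation of the lactam ties the propynyl unit to N4, three atoms away from oxazole C2, so that the 2-azadiene C2=N3–C4=C5 of the electron-rich 5-methoxyoxazole adds across the alkyne in an intramolecular [4+2] cycloaddition that forms C18–C19 and C21–C20 together, and the bridged adduct 9 then loses acetonitrile by retro-[4+2] to give the aromatic 2-methoxyfuran 10. The closest known reaction type is the intramolecular oxazole–alkyne Diels–Alder/retro-Diels–Alder reaction of 5-alkoxyoxazoles carrying an alkyne on a three-atom carbon tether (ynones) or a five-atom tether at C2; the N–Si tether and the unactivated silylalkyne are the new elements. Two rings close: the furan ring (O, C18, C19, C20, C21) by the cycloaddition/cycloreversion pair, and the temporary five-membered ring (N4, C3, C18, C19, Si) as the fused tether ring of the cycloaddition. No stereocentre is created and C3 is not touched; C18 and C20 are set in steps 5 and 6. The step needs regioselectivity (silicon-bearing C19 to C18, methyl-bearing C20 to C21), which the short tether enforces, and it needs loss of MeCN instead of reversal, which the aromatisation to the furan secures. Acidic methanol then cleaves N–Si, opens the methoxyfuran to the γ-keto ester and removes silicon from C19 by ipso-protonation of the β-silyl enol ether (α-silyl ketone), so the tether leaves no trace.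

**Step 5**
Reactants: 11 methyl 2-methyl-4-oxo-4-[(2S)-5-oxopyrrolidin-2-yl]butanoate
Product: 13 (5S)-5-[(2S)-4-methyl-5-oxooxolan-2-yl]pyrrolidin-2-one (C4 epimers of the oxolanone), via hydroxy ester 12 (not isolated)
Conditions: K[BH(s-Bu)3] (1.5 equiv), THF, −78 °C, then 23 °C
Reagents that add atoms: none
Why: Felkin–Anh hydride addition to the ketone anti to the C3–N bond should give the (18S) alcohol, syn to N4, whose alkoxide closes the γ-lactone by transesterification.

**Step 6**
Reactants: 13 (5S)-5-[(2S)-4-methyl-5-oxooxolan-2-yl]pyrrolidin-2-one (C4 epimers)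
Product: 15 (5S)-5-[(2S,4S)-4-methyl-5-oxooxolan-2-yl]pyrrolidin-2-one, via dilithium enolate 14 (not isolated)
Conditions: LiN(i-Pr)2 (2.3 equiv), THF, −78 °C; 2,6-di-tert-butyl-4-methylphenol, −78 °C; aq NH4Cl
Reagents that add atoms: none
Why: Kinetic protonation of the lactone enolate by the bulky phenol from the face opposite the C18 substituent should place the methyl group cis to it (20S).

**Step 7**
Reactants: 15 (5S)-5-[(2S,4S)-4-methyl-5-oxooxolan-2-yl]pyrrolidin-2-one
Product: 17 (5S)-5-[(2S,4S)-5-methoxy-4-methyloxolan-2-yl]pyrrolidin-2-one (anomers), via lactol 16 (not isolated)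
Conditions: i-Bu2AlH (2.5 equiv), CH2Cl2, −78 °C; then HCl in MeOH, −78 to 0 °C
Reagents that add atoms: methanol, CO
Why: Partial reduction of the lactone (the N-aluminated lactam is not reduced at −78 °C) and acid-catalysed acetal formation mask C21 as a methyl acetal that is inert to the bases, hydrides and organolithium reagent used later, with C18 and C20 untouched.

**Step 8**
Reactants: 18 4-chlorobutanoyl chloride; 5 L-alanine methyl ester hydrochloride
Product: 19 methyl N-(4-chlorobutanoyl)-L-alaninate
Conditions: Et3N (2.2 equiv), CH2Cl2, 0 °C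
Reagents that add atoms: none
Why: N-acylation of the amino ester by the acid chloride (Schotten–Baumann type) is much faster than substitution at the primary chloride.

**Step 9**
Reactants: 19 methyl N-(4-chlorobutanoyl)-L-alaninate
Product: 20 2-(3-chloropropyl)-5-methoxy-4-methyl-1,3-oxazole
Conditions: P2O5, CHCl3, 61 °C
Reagents that add atoms: none
Why: The same cyclodehydration of an N-acyl α-amino ester as in step 3 gives the 5-methoxyoxazole and leaves the alkyl chloride intact.

**Step 10**
Reactants: 17 (5S)-5-[(2S,4S)-5-methoxy-4-methyloxolan-2-yl]pyrrolidin-2-one; 20 2-(3-chloropropyl)-5-methoxy-4-methyl-1,3-oxazole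
Product: 21 (5S)-1-[3-(5-methoxy-4-methyl-1,3-oxazol-2-yl)propyl]-5-[(2S,4S)-5-methoxy-4-methyloxolan-2-yl]pyrrolidin-2-one
Conditions: NaH, NaI (cat.), DMF, 0 to 60 °C
Reagents that add atoms: none
Why: SN2 N-alkylation of the lactam sodium salt with iodide catalysis (Finkelstein exchange) forms N4–C5, the acetal and the oxazole being stable to base.

**Step 11**
Reactants: 21 the N-alkyl lactam; 22 but-1-yne
Product: 24 2-{3-[(2S,5S)-2-(but-1-yn-1-yl)-5-[(2S,4S)-5-methoxy-4-methyloxolan-2-yl]pyrrolidin-1-yl]propyl}-5-methoxy-4-methyl-1,3-oxazole, via silyl hemiaminal 23 (not isolated)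
Conditions: IrCl(CO)(PPh3)2 (1 mol %), (Me2SiH)2O, PhMe, 23 °C; then CuBr (10 mol %), 22 (excess), 23 °C, sealed tube
Reagents that add atoms: none
Why: Iridium-catalysed hydrosilylation of the tertiary lactam gives the N,O-silyl hemiaminal, which ionises to the iminium ion and is alkynylated by the copper acetylide (reductive alkynylation of an amide) on the face opposite the C3 substituent, which should set the 2,5-trans pyrrolidine (9aS).

**Step 12**
Reactants: 24 the alkynyl oxazole
Product: 26 the tricyclic butenolide (3S,8R,9aS)-10-ethyl-3-[(2S,4S)-5-methoxy-4-methyloxolan-2-yl] with C9=C10, C11 lactone carbonyl and C8–H, via tricyclic methoxyfuran 25 (not isolated)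
Conditions: 1,2-Cl2C6H4, 180 °C; then wet SiO2, CH2Cl2, 0 °C; Et3N, 23 °C
Reagents that add atoms: water, O
Why: The intramolecular oxazole–alkyne Diels–Alder/retro-Diels–Alder reaction (a type known for 2-(alkynylalkyl)-5-alkoxyoxazoles) closes the azepane ring B and the furan ring C with loss of MeCN, and protonation of the 2-methoxyfuran at C8 followed by base equilibration of the γ-position should give the conjugated butenolide with H8 and H9a on opposite faces of ring B (8R).

**Step 13**
Reactants: 26 the tricyclic butenolide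
Product: 27 the tricyclic lactone (3S,8R,9R,9aS,10S)-10-ethyl-3-[(2S,4S)-5-methoxy-4-methyloxolan-2-yl], γ-lactone O–C8–C9–C10–C11(=O)
Conditions: NaBH4, NiCl2·6H2O (20 mol %), MeOH, −30 °C
Reagents that add atoms: none
Why: Nickel boride conjugate reduction should deliver hydride to C9 on the face of H9a, giving the trans B/C ring fusion (9R), and protonation of the enolate at C10 places the ethyl group trans to the C9–C9a bond (10S).

**Step 14**
Reactants: 28 methyl (2R)-3-bromo-2-methylpropanoate
Product: 29 (2R)-3-bromo-2-methylpropanoic acid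
Conditions: 48 % aq HBr, 60 °C
Reagents that add atoms: water, O
Why: Acid-catalysed ester hydrolysis avoids the base-induced loss of bromide and leaves the stereocentre at C2 untouched.

**Step 15**
Reactants: 27 the tricyclic lactone; 29 (2R)-3-bromo-2-methylpropanoic acid
Product: 32 the spirolactone (3S,8R,9R,9aS,10S,11S,13S) with C21 as lactol (anomers), via lithio carboxylate 30 (not isolated), via hemiketal acid 31 (not isolated)
Conditions: 29, n-BuLi (1.0 equiv), THF, −78 °C; LiC10H8 (2.1 equiv), −78 °C; 27, −78 °C; then 1 M aq HCl, THF, 23 °C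
Reagents that add atoms: water, O
Why: Reductive lithiation gives the β-lithio carboxylate (a homoenolate equivalent), which adds once to the only carbonyl group present, the lactone C11, and acid then closes the spiroketal lactone under thermodynamic control (lactone oxygen on the side of the C10 ethyl group, 11S) and hydrolyses the methyl acetal to the lactol, C13 coming unchanged from 29.

**Step 16**
Reactants: 32 the spirolactone lactol
Product: 33 the target, CNP0419197.1
Conditions: Pr4N[RuO4] (5 mol %), N-methylmorpholine N-oxide, 4 Å molecular sieves, CH2Cl2, 23 °C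
Reagents that add atoms: none
Why: Ley–Griffith oxidation of the lactol to the γ-lactone restores C21 as the carbonyl group without touching any stereocentre.

**Compound list**
1 | prop-1-yn-1-ylmagnesium bromide | CC#C[Mg]Br | starting material
2 | dichlorodimethylsilane | C[Si](C)(Cl)Cl | starting material
3 | chloro(dimethyl)(prop-1-yn-1-yl)silane | CC#C[Si](C)(C)Cl | intermediate
4 | L-pyroglutamic acid, (2S)-5-oxopyrrolidine-2-carboxylic acid | OC(=O)[C@@H]1CCC(=O)N1 | starting material
5 | L-alanine methyl ester hydrochloride | C[C@H](N)C(=O)OC.Cl | starting material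
6 | methyl N-[(2S)-5-oxopyrrolidine-2-carbonyl]-L-alaninate | O=C1CC[C@H](N1)C(=O)N[C@@H](C)C(=O)OC | intermediate
7 | (5S)-5-(5-methoxy-4-methyl-1,3-oxazol-2-yl)pyrrolidin-2-one | O=C1CC[C@H](N1)c2nc(C)c(OC)o2 | intermediate
8 | (5S)-1-[dimethyl(prop-1-yn-1-yl)silyl]-5-(5-methoxy-4-methyl-1,3-oxazol-2-yl)pyrrolidin-2-one | CC#C[Si](C)(C)N1C(=O)CC[C@H]1c2nc(C)c(OC)o2 | intermediate
9 | bridged cycloadduct, 7-oxa-2-azabicyclo[2.2.1]hepta-2,5-diene joined through SiMe2 and N4 to the pyrrolidinone (bridgeheads unassigned) | COC12OC3(N=C1C)C(=C2C)[Si](C)(C)N4C(=O)CC[C@@H]34 | intermediate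
10 | silylated 2-methoxy-3-methylfuran, furan C4 (C19) and lactam N bridged by SiMe2 | COc1oc2c(c1C)[Si](C)(C)N3C(=O)CC[C@@H]23 | intermediate
11 | methyl 2-methyl-4-oxo-4-[(2S)-5-oxopyrrolidin-2-yl]butanoate (C2 epimers) | COC(=O)C(C)CC(=O)[C@@H]1CCC(=O)N1 | intermediate
12 | methyl (4S)-4-hydroxy-2-methyl-4-[(2S)-5-oxopyrrolidin-2-yl]butanoate (formed as potassium alkoxide; C2 epimers) | COC(=O)C(C)C[C@H](O)[C@@H]1CCC(=O)N1 | intermediate
13 | (5S)-5-[(2S)-4-methyl-5-oxooxolan-2-yl]pyrrolidin-2-one (C4 epimers of the oxolanone) | O=C1CC[C@H](N1)[C@@H]2CC(C)C(=O)O2 | intermediate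
14 | dilithium salt of 13 (N-lithio lactam, lithium lactone enolate) | [Li]N1C(=O)CC[C@H]1[C@@H]2CC(C)=C(O[Li])O2 | intermediate
15 | (5S)-5-[(2S,4S)-4-methyl-5-oxooxolan-2-yl]pyrrolidin-2-one | O=C1CC[C@H](N1)[C@@H]2C[C@H](C)C(=O)O2 | intermediate
16 | (5S)-5-[(2S,4S)-5-hydroxy-4-methyloxolan-2-yl]pyrrolidin-2-one (anomers) | O=C1CC[C@H](N1)[C@@H]2C[C@H](C)C(O)O2 | intermediate
17 | (5S)-5-[(2S,4S)-5-methoxy-4-methyloxolan-2-yl]pyrrolidin-2-one (anomers) | O=C1CC[C@H](N1)[C@@H]2C[C@H](C)C(OC)O2 | intermediate
18 | 4-chlorobutanoyl chloride | ClCCCC(Cl)=O | starting material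
19 | methyl N-(4-chlorobutanoyl)-L-alaninate | ClCCCC(=O)N[C@@H](C)C(=O)OC | intermediate
20 | 2-(3-chloropropyl)-5-methoxy-4-methyl-1,3-oxazole | ClCCCc1nc(C)c(OC)o1 | intermediate
21 | (5S)-1-[3-(5-methoxy-4-methyl-1,3-oxazol-2-yl)propyl]-5-[(2S,4S)-5-methoxy-4-methyloxolan-2-yl]pyrrolidin-2-one | O=C1CC[C@H](N1CCCc3nc(C)c(OC)o3)[C@@H]2C[C@H](C)C(OC)O2 | intermediate
22 | but-1-yne | CCC#C | starting material
23 | N,O-silyl hemiaminal of 21 (C9a unassigned) | C[SiH](C)O[Si](C)(C)OC1CC[C@H](N1CCCc3nc(C)c(OC)o3)[C@@H]2C[C@H](C)C(OC)O2 | intermediate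
24 | 2-{3-[(2S,5S)-2-(but-1-yn-1-yl)-5-[(2S,4S)-5-methoxy-4-methyloxolan-2-yl]pyrrolidin-1-yl]propyl}-5-methoxy-4-methyl-1,3-oxazole | CCC#C[C@@H]1CC[C@H](N1CCCc3nc(C)c(OC)o3)[C@@H]2C[C@H](C)C(OC)O2 | intermediate
25 | tricyclic 2-methoxyfuran (3S,9aS): furan O, C8, C9, C10 (ethyl), C11 (OMe) fused at C8–C9 to the pyrrolo[1,2-a]azepane | CCc1c(OC)oc2c1[C@@H]3CC[C@H](N3CCC2)[C@@H]4C[C@H](C)C(OC)O4 | intermediate
26 | tricyclic butenolide (3S,8R,9aS): C9=C10, C11 lactone carbonyl, C8–H | CCC1=C2[C@@H](CCCN3[C@H]2CC[C@H]3[C@@H]4C[C@H](C)C(OC)O4)OC1=O | intermediate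
27 | tricyclic lactone (3S,8R,9R,9aS,10S) | CC[C@H]1[C@H]2[C@@H](CCCN3[C@H]2CC[C@H]3[C@@H]4C[C@H](C)C(OC)O4)OC1=O | intermediate
28 | methyl (2R)-3-bromo-2-methylpropanoate | BrC[C@H](C)C(=O)OC | starting material
29 | (2R)-3-bromo-2-methylpropanoic acid | BrC[C@H](C)C(=O)O | intermediate
30 | lithium (2S)-3-lithio-2-methylpropanoate | [Li]C[C@H](C)C(=O)O[Li] | intermediate
31 | C11 hemiketal carboxylic acid from 27 and 30 (formed as dilithium salt; C11 unassigned) | CC[C@H]1[C@H]2[C@@H](CCCN3[C@H]2CC[C@H]3[C@@H]4C[C@H](C)C(OC)O4)OC1(O)C[C@H](C)C(=O)O | intermediate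
32 | spirolactone (3S,8R,9R,9aS,10S,11S,13S) with C21 as lactol (anomers) | CC[C@H]1[C@H]2[C@@H](CCCN3[C@H]2CC[C@H]3[C@@H]4C[C@H](C)C(O)O4)O[C@]15C[C@H](C)C(=O)O5 | intermediate
33 | CNP0419197.1 | CC[C@H]1[C@H]2[C@@H](CCCN3[C@H]2CC[C@H]3[C@@H]2C[C@H](C)C(=O)O2)O[C@]12C[C@H](C)C(=O)O2 | target

**Count**
Total step count: 16. Longest linear sequence: 12 steps (steps 2, 3, 4, 5, 6, 7, 10, 11, 12, 13, 15, 16, from L-pyroglutamic acid).

**Steps most likely to fail**

1. Step 4. The tethered cycloaddition may be slower than silyl migration from N to O or than thermal loss of the silyl group, so the alkyne may never reach the oxazole. Fallback, from 7 back to 11: 7 is heated with ethynyl 4-methylphenyl sulfone in toluene. This is an intermolecular oxazole–alkyne Diels–Alder/retro-Diels–Alder reaction of a 5-alkoxyoxazole with an electron-poor alkyne, in which the sulfonyl-bearing carbon should join the methoxy-bearing oxazole carbon. It still forms C18–C19 and C21–C20 in one operation and should give the sulfonylfuran (5S)-5-[5-methoxy-4-(4-methylbenzenesulfonyl)furan-2-yl]pyrrolidin-2-one F1. Acidic methanol should open F1 to methyl 2-(4-methylbenzenesulfonyl)-4-oxo-4-[(2S)-5-oxopyrrolidin-2-yl]butanoate F2. C-methylation of the doubly activated carbon (K2CO3, MeI) should give methyl 2-methyl-2-(4-methylbenzenesulfonyl)-4-oxo-4-[(2S)-5-oxopyrrolidin-2-yl]butanoate F3, and reductive desulfonylation with aluminium amalgam (Al–Hg) should give 11.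

2. Step 15. The basic lithio carboxylate may enolise the lactone at C10 or add twice, and the spiro centre may not equilibrate to the wanted configuration. Fallback, from 27 back to 32: 27 is converted with KN(SiMe3)2 and diphenyl chlorophosphate into the ketene acetal phosphate, the C10=C11 enol diphenyl phosphate of 27 F4. Zinc insertion (Zn, LiCl) into 28 gives bromo[(2R)-3-methoxy-2-methyl-3-oxopropyl]zinc F5. Negishi coupling of F4 with F5 under Pd(PPh3)4 catalysis should give the cyclic enol ether ester, methyl (2S)-2-methyl-3-(C11-yl)propanoate of the C10=C11 dihydrofuran F6. Aqueous HCl then protonates C10, the ester carbonyl captures the C11 oxocarbenium ion, and the acetal is hydrolysed, to give 32.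

3. Step 5. Coordination of the reagent to the lactam N–H may override the Felkin–Anh preference and erode the facial selectivity at C18. Fallback, from 11 back to 13: catalyst control replaces substrate control, by a Corey–Bakshi–Shibata reduction of 11 with the (R)-2-methyl-oxazaborolidine catalyst and BH3·SMe2. The larger pyrrolidinone side and the smaller CH2 side of the ketone direct hydride to the face that gives 18S; the hydroxy ester 12 then lactonises to 13 on mild acid treatment. No new compound is made.

**Further compounds**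
F1 | step 4 | (5S)-5-[5-methoxy-4-(4-methylbenzenesulfonyl)furan-2-yl]pyrrolidin-2-one | COc1oc(cc1S(=O)(=O)c2ccc(C)cc2)[C@@H]3CCC(=O)N3
F2 | step 4 | methyl 2-(4-methylbenzenesulfonyl)-4-oxo-4-[(2S)-5-oxopyrrolidin-2-yl]butanoate | COC(=O)C(CC(=O)[C@@H]1CCC(=O)N1)S(=O)(=O)c2ccc(C)cc2
F3 | step 4 | methyl 2-methyl-2-(4-methylbenzenesulfonyl)-4-oxo-4-[(2S)-5-oxopyrrolidin-2-yl]butanoate | COC(=O)C(C)(CC(=O)[C@@H]1CCC(=O)N1)S(=O)(=O)c2ccc(C)cc2
F4 | step 15 | C10=C11 enol diphenyl phosphate (ketene acetal phosphate) of lactone 27 | CCC1[C@H]2[C@@H](CCCN3[C@H]2CC[C@H]3[C@@H]4C[C@H](C)C(OC)O4)OC=1OP(=O)(Oc5ccccc5)Oc6ccccc6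
F5 | step 15 | bromo[(2R)-3-methoxy-2-methyl-3-oxopropyl]zinc | Br[Zn]C[C@H](C)C(=O)OC
F6 | step 15 | methyl (2S)-2-methyl-3-(C11-yl)propanoate of the C10=C11 cyclic enol ether | CCC1[C@H]2[C@@H](CCCN3[C@H]2CC[C@H]3[C@@H]4C[C@H](C)C(OC)O4)OC=1C[C@H](C)C(=O)OC
F0 | step 5 | none | none
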